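# Proposed synthesis of CNP0192639.1 by double asymmetric hydroboration of a bis(Z‑enol ether)

## Analysis of the target

The target is a linear tetra‑aryl neolignan with no macrocycle and one heterocycle. A guaiacyl ring (ring A) and a syringyl ring (ring B) each carry a chain ArCH(OH)–CH(OAr)–CH2OH (C7–C8–C9 on ring A, C7'–C8'–C9' on ring B). The C8 oxygen is the 4‑oxygen of ring B, and the C8' oxygen is the 4‑oxygen of a second syringyl ring (ring C). Ring C is the 2‑aryl group of a 3‑hydroxymethyl‑7‑methoxy‑2,3‑dihydrobenzofuran (ring D with its fused dihydrofuran ring), which carries an (E)‑propenal at C5.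

There are six stereocentres: C7/C8 and C7'/C8' are each erythro and each (R,S), and C2/C3 of the dihydrofuran are trans, (2R,3S). The three pairs are separated by aromatic rings, so none can control another, and the two chain units are the same problem posed twice.

The sensitive groups are the enal, the free phenol para to the C7 carbinol (quinone methide formation under acid or hot base), the two benzylic alcohols β to aryl ethers, and the acid‑labile benzylic C2–O bond of the 2‑arylcoumaran. The difficulty is that the erythro (anti) relationship is the one that enolate aldol chemistry does not deliver directly, since a syn aldol of an aryloxyacetyl donor leads to the threo series. In addition, both ether oxygens sit between two ortho methoxy groups.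

The plan rests on one structural feature. Each erythro C7(OH)–C8(OAr) unit is the syn‑hydration product of a Z enol ether ArCH=C(OAr)CH2OR, with the new hydroxyl on the benzylic carbon and the new hydrogen on the aryloxy carbon. Both units can therefore be set in one operation by a chiral borane.

## Retrosynthetic reasoning

**35 ⇐ 34.** Only O–Si bonds are cut. The last step must be neither acidic nor strongly basic because of the enal, the free para‑hydroxybenzyl alcohol and the coumaran, so all four hydroxyls are carried as silyl ethers and released together with buffered fluoride.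

**34 ⇐ 32.** The aryl–vinyl bond at C5 of ring D is cut. An enal or any other alkene cannot be present during the borane step, so ring D carries a bromide through the synthesis and the three‑carbon enal (as its acetal) is attached afterwards by palladium catalysis.

**32 ⇐ 30.** The two C7–O(H) bonds and the two C8–H bonds are cut, on both chains at once. This is preferred to an aldol cut at C7–C8 because syn addition to a Z enol ether gives the erythro series directly, and because one reagent serves both units. The forward reaction has to place boron on the benzylic carbons, choose one alkene face at each site, and be oxidised before the β‑aryloxy boranes eliminate.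

**30 ⇐ 29 ⇐ 28 ⇐ 20 + 27.** The C7'=C8' double bond is cut, which divides the skeleton into two halves of similar size: the ring C/D phosphonate 20 and the ring A/B aldehyde 27. The olefination must favour the Z enoate (aryl trans to the ester), and the ester is then reduced and silylated without touching the geometry.

**27 ⇐ 26 ⇐ 25 ⇐ 22 + 24; 22 ⇐ 21 + 19; 24 ⇐ 23; 19 ⇐ 18.** The C7=C8 bond is cut in the same way, and the C8–O aryl ether bond is traced to an O–H insertion of phenol 21 with diazo compound 19. Ring B enters as a benzonitrile so that a single hydride step turns the ester into the C9 alcohol and the nitrile into the aldehyde needed for the union. No phenol protecting group is then needed on ring B.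

**20 ⇐ 17 + 19.** The C8'–O bond is cut by the same O–H insertion, here on the hindered ring C phenol, at a stage where no alkene is present.

**17 ⇐ 16 ⇐ 15 ⇐ 12 (through 13 and 14).** The O1–C2 bond of the dihydrofuran is cut. Ionisation of the benzylic carbinol of the desilylated diol gives quinone methide 14, which closes trans to the fixed C3 substituent. Only C3 therefore has to be made in absolute terms, and the carbinol configuration is irrelevant.

**12 ⇐ 11 ⇐ 7 + 9; 9 ⇐ 8.** The bond between the future C2 and C3 is cut by an auxiliary‑controlled aldol reaction of arylacetyl imide 7 with aldehyde 9. This sets C3 reliably, and the auxiliary is removed reductively to give the C3 hydroxymethyl group.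

**7 ⇐ 5 ⇐ 3 ⇐ 2 ⇐ 1.** The arylacetic acid is reached from aldehyde 1 by a one‑carbon homologation, with the ring D phenol silylated.

## Alternatives that were turned down

**Alternative 1:** The disconnection is the O1–C2 bond of the dihydrofuran. In the forward step, mild acid converts the acyclic diol A2 (either carbinol epimer) into the para‑quinone methide A3, and the ring D phenol adds to it in a 5‑exo closure to give the trans coumaran phenol A1.
- For it: the closure is stereoconvergent, the trans outcome is favoured both kinetically and thermodynamically, and the precursor needs only one stereocentre from an aldol reaction.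
- Against it for this target: it builds the plan around the dihydrofuran ring and the two stereocentres that are easiest to make. The four chain centres remain, and stepwise auxiliary aldol chemistry would deliver them in the threo series, so each unit would need a later correction. The closure also has to be done early, because acid at a late stage would ionise C7 and C7' as well.
- Comparison: on certainty of its key step this alternative is stronger than the chosen one. The chosen route keeps that strength by using the same kind of closure as a supporting step (step 8; A1 has the structure of compound 15). In addition it sets four stereocentres in one operation in the erythro series.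

**Alternative 2:** The disconnection is the C3a–C3 bond together with the exocyclic CH2–O bond. In the forward step the aryl radical from iodide A5, a branched allyl aryl ether made enantioenriched by asymmetric allylic etherification, cyclises 5‑exo onto the vinyl group. The primary radical is trapped by TEMPO to give A4.
- For it: C2 is set catalytically, the ring and the oxygenated C3 side chain form together, and ring D already carries a formyl group, so no palladium coupling is needed at the end. To the coumaran it is the shortest of the approaches.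
- Against it: C3 is set under kinetic control relative to C2, with no means of later correction, so a cis/trans mixture is likely. The ether carbon of A5 is benzylic, allylic and attached to a very electron‑rich ring, so ionisation and rearrangement to the linear ether can erode the enantiomeric purity. The phenol to be allylated is flanked by iodine and methoxy. The N–O bond must be cleaved in a further step, and the formyl group would have to be masked before any borane chemistry.
- Comparison: it is stronger on step count to the ring. The chosen route offers a coumaran whose two centres are secured by an auxiliary and by thermodynamics, and a ring D bromide that is inert to the borane. The four chain centres would still be unsolved.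

**Alternative 3:** The disconnection is the C2–C3 bond. In the forward step the donor/acceptor carbene from diazo ester A7 and Rh2(S‑PTTL)4 inserts into the benzylic C–H of the ortho syringylmethyl ether to give the cis ester A8, and methoxide epimerises C3 to the trans ester A6.
- For it: the enantiocontrol is catalytic, the C–H bond is strongly activated, a C–C bond of the ring is made directly, and the bromide is in place.
- Against it: A7 needs the same arylacetate homologation as the chosen route plus a diazo transfer. The enantioselectivity depends on a catalyst–substrate match for an unusually electron‑rich benzyl ether. The epimerisation passes through an ester enolate that can expel the C2 aryloxide and re‑close, which would scramble C2. An ester reduction follows.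
- Comparison: on reagent economy it is stronger, since no stoichiometric auxiliary is used. The chosen route offers configurational security of the coumaran. As with the other two alternatives, the harder half of the molecule, the two erythro units, is not addressed by the key step.

Key step: step 21

## Remarks on the chemistry

- Locants: C7–C9 is the chain on ring A, C7'–C9' the chain on ring B, C2/C3 the dihydrofuran carbons.
- Abbreviations: TBS = tert‑butyldimethylsilyl, TIPS = triisopropylsilyl, TBSO‑methyl = CH2OTBS, Ipc = isopinocampheyl.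
- Step counting: a two‑stage operation with a single purification counts as one step.
- Assumption: the alkene face attacked by IpcBH2 is assigned by the empirical rule for trisubstituted alkenes (below); if it proves opposite on aryloxy enol ethers, the reagent from (1R)‑(+)‑α‑pinene is used with no other change.

## Route

Step 1
Reactants: 1 5-bromo-2-hydroxy-3-methoxybenzaldehyde
Product: 2 5-bromo-3-methoxy-2-(triisopropylsilyloxy)benzaldehyde
Conditions: TIPSCl, imidazole, DMF, rt
Reagents that add atoms: triisopropylsilyl chloride, CC(C)[Si](Cl)(C(C)C)C(C)C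
Why: O‑silylation of the phenol; the TIPS aryl ether should survive the ylide, aqueous acid, chlorite, boron enolate and borohydride of steps 2–7 and is removed together with the ring C silyl ether in step 8.

Step 2
Reactants: 2 5-bromo-3-methoxy-2-(triisopropylsilyloxy)benzaldehyde
Product: 3 [4-bromo-2-methoxy-6-(2-methoxyethenyl)phenoxy]triisopropylsilane (E/Z mixture)
Conditions: MeOCH2PPh3Cl, KOtBu, THF, 0 °C → rt
Reagents that add atoms: (methoxymethyl)triphenylphosphonium chloride, COC[P+](c1ccccc1)(c1ccccc1)c1ccccc1.[Cl-]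
Why: Wittig olefination with the methoxymethylene ylide adds the one carbon needed for the arylacetic acid; both alkene isomers lead to the same aldehyde.

Step 3
Reactants: 3 [4-bromo-2-methoxy-6-(2-methoxyethenyl)phenoxy]triisopropylsilane
Product: 5 2-[5-bromo-3-methoxy-2-(triisopropylsilyloxy)phenyl]acetic acid, via arylacetaldehyde 4 (not isolated)
Conditions: 2 M HCl, THF, 40 °C; then NaClO2, NaH2PO4, 2-methyl-2-butene, tBuOH/H2O, 0 °C → rt
Reagents that add atoms: water, O; sodium chlorite, [Na+].[O-]Cl=O
Why: Acid hydrolysis of the enol ether followed by Pinnick oxidation of the crude, enolisable aldehyde; the alkene scavenger removes hypochlorite so that the electron‑rich ring is not chlorinated, and the aryl TIPS ether is stable to both stages.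

Step 4
Reactants: 5 2-[5-bromo-3-methoxy-2-(triisopropylsilyloxy)phenyl]acetic acid
Product: 7 (4R)-4-benzyl-3-{2-[5-bromo-3-methoxy-2-(triisopropylsilyloxy)phenyl]acetyl}oxazolidin-2-one, via mixed pivalic anhydride 6 (not isolated)
Conditions: PivCl, Et3N, THF, −20 °C; then (R)-4-benzyloxazolidin-2-one, LiCl, −20 °C → rt
Reagents that add atoms: (R)-4-benzyloxazolidin-2-one, O=C1N[C@H](Cc2ccccc2)CO1
Why: N‑Acylation of the oxazolidinone through the mixed anhydride, which is attacked at the less hindered arylacetyl carbonyl; the R auxiliary is chosen so that the aldol of step 6 gives the 3S centre of the coumaran.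

Step 5
Reactants: 8 4-hydroxy-3,5-dimethoxybenzaldehyde (syringaldehyde)
Product: 9 4-(tert-butyldimethylsilyloxy)-3,5-dimethoxybenzaldehyde
Conditions: TBSCl, imidazole, DMF, rt
Reagents that add atoms: tert-butyldimethylsilyl chloride, CC(C)(C)[Si](C)(C)Cl
Why: Silylation of the phenol, which would otherwise quench the boron enolate; the aryl TBS ether is cleaved by fluoride in step 8.

Step 6
Reactants: 7 (4R)-4-benzyl-3-{2-[5-bromo-3-methoxy-2-(triisopropylsilyloxy)phenyl]acetyl}oxazolidin-2-one; 9 4-(tert-butyldimethylsilyloxy)-3,5-dimethoxybenzaldehyde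
Product: 11 (4R)-4-benzyl-3-{(2R,3R)-2-[5-bromo-3-methoxy-2-(triisopropylsilyloxy)phenyl]-3-[4-(tert-butyldimethylsilyloxy)-3,5-dimethoxyphenyl]-3-hydroxypropanoyl}oxazolidin-2-one, via Z dibutylboron enolate 10 (not isolated)
Conditions: nBu2BOTf, iPr2NEt, CH2Cl2, −78 → 0 °C; then 9, −78 → 0 °C; pH 7 buffer, MeOH, H2O2, 0 °C
Reagents that add atoms: none
Why: Evans aldol reaction: the Z boron enolate adds through a closed chair transition state on the enolate face left open by the benzyl group, which should give the syn adduct and set the α‑carbon as R (the future C3, S after reduction). The carbinol configuration does not matter because it is erased in step 8.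

Step 7
Reactants: 11 (4R)-4-benzyl-3-{(2R,3R)-2-[5-bromo-3-methoxy-2-(triisopropylsilyloxy)phenyl]-3-[4-(tert-butyldimethylsilyloxy)-3,5-dimethoxyphenyl]-3-hydroxypropanoyl}oxazolidin-2-one
Product: 12 (1R,2S)-2-[5-bromo-3-methoxy-2-(triisopropylsilyloxy)phenyl]-1-[4-(tert-butyldimethylsilyloxy)-3,5-dimethoxyphenyl]propane-1,3-diol
Conditions: LiBH4, MeOH (1 equiv), THF, 0 °C
Reagents that add atoms: none
Why: Reductive removal of the auxiliary by borohydride attack at the exocyclic imide carbonyl gives the primary alcohol and returns the oxazolidinone; low temperature and the absence of free base guard the α‑aryl centre against retro‑aldol cleavage and epimerisation.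

Step 8
Reactants: 12 (1R,2S)-2-[5-bromo-3-methoxy-2-(triisopropylsilyloxy)phenyl]-1-[4-(tert-butyldimethylsilyloxy)-3,5-dimethoxyphenyl]propane-1,3-diol
Product: 15 4-[(2R,3S)-5-bromo-3-(hydroxymethyl)-7-methoxy-2,3-dihydro-1-benzofuran-2-yl]-2,6-dimethoxyphenol, via desilylated tetraol 13 (not isolated), via para-quinone methide 14 (not isolated)
Conditions: TBAF, AcOH, THF, 0 °C; aqueous work-up; then TsOH·H2O (cat.), MeCN, 0 °C → rt
Reagents that add atoms: none
Why: Fluoride frees both phenols; catalytic acid then ionises the para‑hydroxybenzylic carbinol to quinone methide 14, and the ring D phenol adds to its exocyclic carbon in a 5‑exo‑trig closure. The aryl group at C2 ends trans to the C3 hydroxymethyl group, as the less crowded and more stable arrangement, so C2 (R) is set by the C3 centre from step 6.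

Step 9
Reactants: 15 4-[(2R,3S)-5-bromo-3-(hydroxymethyl)-7-methoxy-2,3-dihydro-1-benzofuran-2-yl]-2,6-dimethoxyphenol
Product: 16 (2R,3S)-5-bromo-3-(TBSO-methyl)-2-[4-(tert-butyldimethylsilyloxy)-3,5-dimethoxyphenyl]-7-methoxy-2,3-dihydro-1-benzofuran
Conditions: TBSCl (2.5 equiv), imidazole, DMF, rt
Reagents that add atoms: tert-butyldimethylsilyl chloride, CC(C)(C)[Si](C)(C)Cl
Why: Exhaustive silylation of the primary alcohol and the phenol; this avoids relying on a selective mono‑silylation of the alcohol next to a phenol.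

Step 10
Reactants: 16 (2R,3S)-5-bromo-3-(TBSO-methyl)-2-[4-(tert-butyldimethylsilyloxy)-3,5-dimethoxyphenyl]-7-methoxy-2,3-dihydro-1-benzofuran
Product: 17 4-[(2R,3S)-5-bromo-3-(TBSO-methyl)-7-methoxy-2,3-dihydro-1-benzofuran-2-yl]-2,6-dimethoxyphenol
Conditions: Cs2CO3, DMF/H2O (10:1), rt
Reagents that add atoms: none
Why: Chemoselective cleavage of the aryl silyl ether: hydroxide attack at silicon is driven by the phenoxide leaving group, while the primary alkyl TBS ether is inert under these conditions.

Step 11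
Reactants: 18 triethyl phosphonoacetate
Product: 19 triethyl diazophosphonoacetate
Conditions: NaH, THF, 0 °C; 4-acetamidobenzenesulfonyl azide, 0 °C → rt
Reagents that add atoms: 4-acetamidobenzenesulfonyl azide, CC(=O)Nc1ccc(cc1)S(=O)(=O)N=[N+]=[N-]
Why: Regitz diazo transfer to the doubly activated methylene group.

Step 12
Reactants: 17 4-[(2R,3S)-5-bromo-3-(TBSO-methyl)-7-methoxy-2,3-dihydro-1-benzofuran-2-yl]-2,6-dimethoxyphenol; 19 triethyl diazophosphonoacetate
Product: 20 triethyl 2-{4-[(2R,3S)-5-bromo-3-(TBSO-methyl)-7-methoxy-2,3-dihydro-1-benzofuran-2-yl]-2,6-dimethoxyphenoxy}-2-phosphonoacetate (epimers at the phosphonate carbon)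
Conditions: Rh2(OAc)4 (2 mol%), toluene, 80 °C, slow addition of 19
Reagents that add atoms: none
Why: Rhodium carbenoid O–H insertion into the phenol makes the hindered C8'–O aryl ether bond without an SN2 step at a crowded phenoxide; no alkene is present at this stage, and the new stereocentre is lost in step 18.

Step 13
Reactants: 21 4-hydroxy-3,5-dimethoxybenzonitrile; 19 triethyl diazophosphonoacetate
Product: 22 triethyl 2-(4-cyano-2,6-dimethoxyphenoxy)-2-phosphonoacetate
Conditions: Rh2(OAc)4 (2 mol%), toluene, 80 °C, slow addition of 19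
Reagents that add atoms: none
Why: The same O–H insertion makes the C8–O bond; insertion into the phenol is much faster than ylide formation at the nitrile when the nitrile is not in excess.

Step 14
Reactants: 23 4-hydroxy-3-methoxybenzaldehyde (vanillin)
Product: 24 3-methoxy-4-(triisopropylsilyloxy)benzaldehyde
Conditions: TIPSCl, imidazole, DMF, rt
Reagents that add atoms: triisopropylsilyl chloride, CC(C)[Si](Cl)(C(C)C)C(C)C
Why: Silylation of the ring A phenol; the TIPS aryl ether is meant to last to the final step and to withstand the hydride, borane and mildly basic steps better than a TBS aryl ether.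

Step 15
Reactants: 22 triethyl 2-(4-cyano-2,6-dimethoxyphenoxy)-2-phosphonoacetate; 24 3-methoxy-4-(triisopropylsilyloxy)benzaldehyde
Product: 25 ethyl (Z)-2-(4-cyano-2,6-dimethoxyphenoxy)-3-[3-methoxy-4-(triisopropylsilyloxy)phenyl]prop-2-enoate
Conditions: NaH, THF, 0 °C; then 24, 0 °C → rt
Reagents that add atoms: none
Why: Horner–Wadsworth–Emmons olefination; as usual for α‑oxygenated phosphonoacetates and aryl aldehydes the ester should end trans to the aryl group, which is the Z enol ether (aryl and aryloxy cis). Any E isomer is removed by chromatography.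

Step 16
Reactants: 25 ethyl (Z)-2-(4-cyano-2,6-dimethoxyphenoxy)-3-[3-methoxy-4-(triisopropylsilyloxy)phenyl]prop-2-enoate
Product: 26 4-({(Z)-3-hydroxy-1-[3-methoxy-4-(triisopropylsilyloxy)phenyl]prop-1-en-2-yl}oxy)-3,5-dimethoxybenzaldehyde
Conditions: iBu2AlH (4.5 equiv), CH2Cl2, −78 → −20 °C; aq. KNaC4H4O6 (potassium sodium tartrate), then 1 M citric acid, 0 °C
Reagents that add atoms: water, O
Why: Hydride reduction in which the ester takes two hydrides to the allylic alcohol while the nitrile stops at the aluminium iminate, which the aqueous work-up hydrolyses to the aldehyde; the alkene geometry is untouched.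

Step 17
Reactants: 26 4-({(Z)-3-hydroxy-1-[3-methoxy-4-(triisopropylsilyloxy)phenyl]prop-1-en-2-yl}oxy)-3,5-dimethoxybenzaldehyde
Product: 27 4-({(Z)-3-(tert-butyldimethylsilyloxy)-1-[3-methoxy-4-(triisopropylsilyloxy)phenyl]prop-1-en-2-yl}oxy)-3,5-dimethoxybenzaldehyde
Conditions: TBSCl, imidazole, CH2Cl2, 0 °C → rt
Reagents that add atoms: tert-butyldimethylsilyl chloride, CC(C)(C)[Si](C)(C)Cl
Why: Silylation of the primary allylic alcohol, so that it does not consume base in step 18 or hydride in step 21.

Step 18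
Reactants: 20 triethyl 2-{4-[(2R,3S)-5-bromo-3-(TBSO-methyl)-7-methoxy-2,3-dihydro-1-benzofuran-2-yl]-2,6-dimethoxyphenoxy}-2-phosphonoacetate; 27 4-({(Z)-3-(tert-butyldimethylsilyloxy)-1-[3-methoxy-4-(triisopropylsilyloxy)phenyl]prop-1-en-2-yl}oxy)-3,5-dimethoxybenzaldehyde
Product: 28 ethyl (Z)-2-{4-[(2R,3S)-5-bromo-3-(TBSO-methyl)-7-methoxy-2,3-dihydro-1-benzofuran-2-yl]-2,6-dimethoxyphenoxy}-3-[4-({(Z)-3-(tert-butyldimethylsilyloxy)-1-[3-methoxy-4-(triisopropylsilyloxy)phenyl]prop-1-en-2-yl}oxy)-3,5-dimethoxyphenyl]prop-2-enoate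
Conditions: NaH, THF, 0 °C; then 27, 0 °C → rt
Reagents that add atoms: none
Why: Horner–Wadsworth–Emmons union of the two halves, forming C7'=C8' with the same expected preference for the Z enol ether as in step 15; the first enol ether, the silyl ethers and the bromide are inert to the phosphonate anion.

Step 19
Reactants: 28 the Z,Z enoate of step 18
Product: 29 (Z)-2-{4-[(2R,3S)-5-bromo-3-(TBSO-methyl)-7-methoxy-2,3-dihydro-1-benzofuran-2-yl]-2,6-dimethoxyphenoxy}-3-[4-({(Z)-3-(tert-butyldimethylsilyloxy)-1-[3-methoxy-4-(triisopropylsilyloxy)phenyl]prop-1-en-2-yl}oxy)-3,5-dimethoxyphenyl]prop-2-en-1-ol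
Conditions: iBu2AlH (2.5 equiv), CH2Cl2, −78 °C; aq. KNaC4H4O6 (potassium sodium tartrate)
Reagents that add atoms: none
Why: 1,2‑Reduction of the α‑aryloxy enoate to the allylic alcohol; the aryl bromide, silyl ethers and both enol ethers are stable to the hydride at −78 °C.

Step 20
Reactants: 29 the allylic alcohol of step 19
Product: 30 bis(Z-enol ether): the C9' TBS ether of 29 (2R,3S; TBS ethers at C9 and C9' and at the coumaran CH2O; TIPS ether on ring A; bromide at C5 of ring D)
Conditions: TBSCl, imidazole, DMF, rt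
Reagents that add atoms: tert-butyldimethylsilyl chloride, CC(C)(C)[Si](C)(C)Cl
Why: Silylation of the last free hydroxyl, so that the substrate of the key step has no O–H bond to consume the borane.

Step 21
Reactants: 30 bis(Z-enol ether)
Product: 32 (7R,8S,7'R,8'S)-bis(erythro benzylic alcohol): 30 with OH added at C7 and C7' and H at C8 and C8' (all silyl ethers and the bromide retained), via bis(isopinocampheylboryl) adduct 31 (not isolated)
Conditions: (IpcBH2)2·TMEDA [from (1S)-(−)-α-pinene], BF3·OEt2, THF, rt; then 30, −25 °C (to 0 °C only if needed); then NaBO3·4H2O, THF/H2O, 0 °C → rt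
Reagents that add atoms: sodium perborate tetrahydrate, [Na+].[Na+].O[B-]1(O)OO[B-](O)(O)OO1
Why: The B–H bond of IpcBH2 adds in a concerted four‑centre syn fashion to each Z enol ether, with boron on C7 and C7' (the only CH terminus, β to the ether oxygen and benzylic) and hydrogen on C8 and C8'; perborate then replaces each C–B bond by C–OH with retention, through adduct 31. The closest known reaction type is the asymmetric hydroboration–oxidation of trisubstituted alkenes and trisubstituted enol ethers with isopinocampheylboranes, which gives anti β‑alkoxy alcohols; aryloxy enol ethers and two additions in one molecule extend that scope. No ring is closed. C8 and C8' are fixed relative to C7 and C7' by syn addition to the Z geometry, which is the erythro relationship; the absolute sense at C7 and C7' is set by the reagent. Since the reagent from (+)‑α‑pinene gives S carbinols from 2‑methyl‑2‑butene and 1‑methylcyclopentene, the reagent from (−)‑α‑pinene should give 7R,8S and 7'R,8'S. The step needs regioselectivity (secured by the oxygen substituent and the substitution pattern), clean Z geometry (from steps 15 and 18), the same face at two like sites (one reagent, with the coumaran centres too remote to interfere) and oxidation before the β‑aryloxy boranes eliminate (low temperature, mild oxidant at 0 °C). Because the coumaran is already a single enantiomer, a wrong‑face addition at either site gives a diastereomer that can be removed by chromatography, so this step decides diastereomeric and not enantiomeric purity. The aryl bromide, silyl ethers and aryl ethers are inert to the borane and to perborate.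

Step 22
Reactants: 32 (7R,8S,7'R,8'S)-bis(erythro benzylic alcohol)
Product: 34 (E)-enal: 32 with the ring D bromide replaced by (E)-CH=CH–CHO, via cinnamaldehyde diethyl acetal 33 (not isolated)
Conditions: acrolein diethyl acetal, Pd(OAc)2, nBu4NOAc, K2CO3, KCl, DMF, 90 °C; then 1 M HCl, THF, 0 °C
Reagents that add atoms: acrolein diethyl acetal, C=CC(OCC)OCC; water, O
Why: Heck reaction: the ring D bromide adds oxidatively to zerovalent palladium formed from Pd(OAc)2, the acetal alkene inserts, and β‑hydride elimination toward the benzylic hydrogen gives the E cinnamyl acetal 33. Brief dilute acid then unmasks the enal without ionising the benzylic alcohols.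

Step 23
Reactants: 34 (E)-enal with three TBS ethers and one TIPS ether
Product: 35 CNP0192639.1 (7R,8S,7'R,8'S,2R,3S)
Conditions: TBAF, AcOH, THF, 0 °C → rt
Reagents that add atoms: none
Why: Fluoride cleavage of the three alkyl TBS ethers and the aryl TIPS ether in one operation; acetic acid buffering keeps the medium near neutral so that the enal, the para‑hydroxybenzyl alcohol and the coumaran are not exposed to base or acid.

## Compound list

1 | 5-bromo-2-hydroxy-3-methoxybenzaldehyde | COc1cc(Br)cc(C=O)c1O | starting material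
2 | 5-bromo-3-methoxy-2-(triisopropylsilyloxy)benzaldehyde | COc1cc(Br)cc(C=O)c1O[Si](C(C)C)(C(C)C)C(C)C | intermediate
3 | [4-bromo-2-methoxy-6-(2-methoxyethenyl)phenoxy]triisopropylsilane (E/Z mixture) | COC=Cc1cc(Br)cc(OC)c1O[Si](C(C)C)(C(C)C)C(C)C | intermediate
4 | 2-[5-bromo-3-methoxy-2-(triisopropylsilyloxy)phenyl]acetaldehyde | COc1cc(Br)cc(CC=O)c1O[Si](C(C)C)(C(C)C)C(C)C | intermediate (not isolated)
5 | 2-[5-bromo-3-methoxy-2-(triisopropylsilyloxy)phenyl]acetic acid | COc1cc(Br)cc(CC(=O)O)c1O[Si](C(C)C)(C(C)C)C(C)C | intermediate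
6 | 2-[5-bromo-3-methoxy-2-(triisopropylsilyloxy)phenyl]acetic pivalic anhydride | COc1cc(Br)cc(CC(=O)OC(=O)C(C)(C)C)c1O[Si](C(C)C)(C(C)C)C(C)C | intermediate (not isolated)
7 | (4R)-4-benzyl-3-{2-[5-bromo-3-methoxy-2-(triisopropylsilyloxy)phenyl]acetyl}oxazolidin-2-one | COc1cc(Br)cc(CC(=O)N2C(=O)OC[C@H]2Cc2ccccc2)c1O[Si](C(C)C)(C(C)C)C(C)C | intermediate
8 | 4-hydroxy-3,5-dimethoxybenzaldehyde (syringaldehyde) | COc1cc(C=O)cc(OC)c1O | starting material
9 | 4-(tert-butyldimethylsilyloxy)-3,5-dimethoxybenzaldehyde | COc1cc(C=O)cc(OC)c1O[Si](C)(C)C(C)(C)C | intermediate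
10 | (4R)-4-benzyl-3-{(Z)-1-(dibutylboryloxy)-2-[5-bromo-3-methoxy-2-(triisopropylsilyloxy)phenyl]ethenyl}oxazolidin-2-one | CCCCB(CCCC)O/C(=C\c1cc(Br)cc(OC)c1O[Si](C(C)C)(C(C)C)C(C)C)N1C(=O)OC[C@H]1Cc1ccccc1 | intermediate (not isolated)
11 | (4R)-4-benzyl-3-{(2R,3R)-2-[5-bromo-3-methoxy-2-(triisopropylsilyloxy)phenyl]-3-[4-(tert-butyldimethylsilyloxy)-3,5-dimethoxyphenyl]-3-hydroxypropanoyl}oxazolidin-2-one | COc1cc(Br)cc([C@@H](C(=O)N2C(=O)OC[C@H]2Cc2ccccc2)[C@@H](O)c2cc(OC)c(O[Si](C)(C)C(C)(C)C)c(OC)c2)c1O[Si](C(C)C)(C(C)C)C(C)C | intermediate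
12 | (1R,2S)-2-[5-bromo-3-methoxy-2-(triisopropylsilyloxy)phenyl]-1-[4-(tert-butyldimethylsilyloxy)-3,5-dimethoxyphenyl]propane-1,3-diol | COc1cc(Br)cc([C@@H](CO)[C@@H](O)c2cc(OC)c(O[Si](C)(C)C(C)(C)C)c(OC)c2)c1O[Si](C(C)C)(C(C)C)C(C)C | intermediate
13 | (1R,2S)-2-(5-bromo-2-hydroxy-3-methoxyphenyl)-1-(4-hydroxy-3,5-dimethoxyphenyl)propane-1,3-diol | COc1cc(Br)cc([C@@H](CO)[C@@H](O)c2cc(OC)c(O)c(OC)c2)c1O | intermediate (not isolated)
14 | 4-[(2S)-2-(5-bromo-2-hydroxy-3-methoxyphenyl)-3-hydroxypropylidene]-2,6-dimethoxycyclohexa-2,5-dien-1-one | COC1=CC(=C[C@H](CO)c2cc(Br)cc(OC)c2O)C=C(OC)C1=O | intermediate (not isolated)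
15 | 4-[(2R,3S)-5-bromo-3-(hydroxymethyl)-7-methoxy-2,3-dihydro-1-benzofuran-2-yl]-2,6-dimethoxyphenol | COc1cc([C@@H]2Oc3c(OC)cc(Br)cc3[C@H]2CO)cc(OC)c1O | intermediate
16 | (2R,3S)-5-bromo-3-(TBSO-methyl)-2-[4-(tert-butyldimethylsilyloxy)-3,5-dimethoxyphenyl]-7-methoxy-2,3-dihydro-1-benzofuran | COc1cc([C@@H]2Oc3c(OC)cc(Br)cc3[C@H]2CO[Si](C)(C)C(C)(C)C)cc(OC)c1O[Si](C)(C)C(C)(C)C | intermediate
17 | 4-[(2R,3S)-5-bromo-3-(TBSO-methyl)-7-methoxy-2,3-dihydro-1-benzofuran-2-yl]-2,6-dimethoxyphenol | COc1cc([C@@H]2Oc3c(OC)cc(Br)cc3[C@H]2CO[Si](C)(C)C(C)(C)C)cc(OC)c1O | intermediate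
18 | triethyl phosphonoacetate | CCOC(=O)CP(=O)(OCC)OCC | starting material
19 | triethyl diazophosphonoacetate | CCOC(=O)C(=[N+]=[N-])P(=O)(OCC)OCC | intermediate
20 | triethyl 2-{4-[(2R,3S)-5-bromo-3-(TBSO-methyl)-7-methoxy-2,3-dihydro-1-benzofuran-2-yl]-2,6-dimethoxyphenoxy}-2-phosphonoacetate (epimers at the phosphonate carbon) | COc1cc([C@@H]2Oc3c(OC)cc(Br)cc3[C@H]2CO[Si](C)(C)C(C)(C)C)cc(OC)c1OC(C(=O)OCC)P(=O)(OCC)OCC | intermediate
21 | 4-hydroxy-3,5-dimethoxybenzonitrile | COc1cc(C#N)cc(OC)c1O | starting material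
22 | triethyl 2-(4-cyano-2,6-dimethoxyphenoxy)-2-phosphonoacetate | COc1cc(C#N)cc(OC)c1OC(C(=O)OCC)P(=O)(OCC)OCC | intermediate
23 | 4-hydroxy-3-methoxybenzaldehyde (vanillin) | COc1cc(C=O)ccc1O | starting material
24 | 3-methoxy-4-(triisopropylsilyloxy)benzaldehyde | COc1cc(C=O)ccc1O[Si](C(C)C)(C(C)C)C(C)C | intermediate
25 | ethyl (Z)-2-(4-cyano-2,6-dimethoxyphenoxy)-3-[3-methoxy-4-(triisopropylsilyloxy)phenyl]prop-2-enoate | COc1cc(/C=C(/C(=O)OCC)Oc2c(OC)cc(C#N)cc2OC)ccc1O[Si](C(C)C)(C(C)C)C(C)C | intermediate
26 | 4-({(Z)-3-hydroxy-1-[3-methoxy-4-(triisopropylsilyloxy)phenyl]prop-1-en-2-yl}oxy)-3,5-dimethoxybenzaldehyde | COc1cc(/C=C(/CO)Oc2c(OC)cc(C=O)cc2OC)ccc1O[Si](C(C)C)(C(C)C)C(C)C | intermediate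
27 | 4-({(Z)-3-(tert-butyldimethylsilyloxy)-1-[3-methoxy-4-(triisopropylsilyloxy)phenyl]prop-1-en-2-yl}oxy)-3,5-dimethoxybenzaldehyde | COc1cc(/C=C(/CO[Si](C)(C)C(C)(C)C)Oc2c(OC)cc(C=O)cc2OC)ccc1O[Si](C(C)C)(C(C)C)C(C)C | intermediate
28 | ethyl (Z)-2-{4-[(2R,3S)-5-bromo-3-(TBSO-methyl)-7-methoxy-2,3-dihydro-1-benzofuran-2-yl]-2,6-dimethoxyphenoxy}-3-[4-({(Z)-3-(tert-butyldimethylsilyloxy)-1-[3-methoxy-4-(triisopropylsilyloxy)phenyl]prop-1-en-2-yl}oxy)-3,5-dimethoxyphenyl]prop-2-enoate | COc1cc(/C=C(/CO[Si](C)(C)C(C)(C)C)Oc2c(OC)cc(/C=C(/C(=O)OCC)Oc3c(OC)cc([C@@H]4Oc5c(OC)cc(Br)cc5[C@H]4CO[Si](C)(C)C(C)(C)C)cc3OC)cc2OC)ccc1O[Si](C(C)C)(C(C)C)C(C)C | intermediate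
29 | allylic alcohol from 28 (ester reduced to C9' CH2OH; both alkenes Z; 2R,3S) | COc1cc(/C=C(/CO[Si](C)(C)C(C)(C)C)Oc2c(OC)cc(/C=C(/CO)Oc3c(OC)cc([C@@H]4Oc5c(OC)cc(Br)cc5[C@H]4CO[Si](C)(C)C(C)(C)C)cc3OC)cc2OC)ccc1O[Si](C(C)C)(C(C)C)C(C)C | intermediate
30 | bis(Z-enol ether): C9' TBS ether of 29 | COc1cc(/C=C(/CO[Si](C)(C)C(C)(C)C)Oc2c(OC)cc(/C=C(/CO[Si](C)(C)C(C)(C)C)Oc3c(OC)cc([C@@H]4Oc5c(OC)cc(Br)cc5[C@H]4CO[Si](C)(C)C(C)(C)C)cc3OC)cc2OC)ccc1O[Si](C(C)C)(C(C)C)C(C)C | intermediate
31 | bis(borane) adduct of 30: B(H)Ipc at C7 and C7', H at C8 and C8', Ipc from (−)-α-pinene | COc1cc([C@@H](B[C@H]2C[C@H]3C[C@@H]([C@@H]2C)C3(C)C)[C@H](CO[Si](C)(C)C(C)(C)C)Oc2c(OC)cc([C@@H](B[C@H]3C[C@H]4C[C@@H]([C@@H]3C)C4(C)C)[C@H](CO[Si](C)(C)C(C)(C)C)Oc3c(OC)cc([C@@H]4Oc5c(OC)cc(Br)cc5[C@H]4CO[Si](C)(C)C(C)(C)C)cc3OC)cc2OC)ccc1O[Si](C(C)C)(C(C)C)C(C)C | intermediate (not isolated)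
32 | (7R,8S,7'R,8'S)-bis(erythro benzylic alcohol) with three TBS ethers, one TIPS ether and the ring D bromide | COc1cc([C@@H](O)[C@H](CO[Si](C)(C)C(C)(C)C)Oc2c(OC)cc([C@@H](O)[C@H](CO[Si](C)(C)C(C)(C)C)Oc3c(OC)cc([C@@H]4Oc5c(OC)cc(Br)cc5[C@H]4CO[Si](C)(C)C(C)(C)C)cc3OC)cc2OC)ccc1O[Si](C(C)C)(C(C)C)C(C)C | intermediate
33 | 32 with (E)-CH=CH–CH(OEt)2 in place of bromine | COc1cc([C@@H](O)[C@H](CO[Si](C)(C)C(C)(C)C)Oc2c(OC)cc([C@@H](O)[C@H](CO[Si](C)(C)C(C)(C)C)Oc3c(OC)cc([C@@H]4Oc5c(OC)cc(/C=C/C(OCC)OCC)cc5[C@H]4CO[Si](C)(C)C(C)(C)C)cc3OC)cc2OC)ccc1O[Si](C(C)C)(C(C)C)C(C)C | intermediate (not isolated)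
34 | 32 with (E)-CH=CH–CHO in place of bromine | COc1cc([C@@H](O)[C@H](CO[Si](C)(C)C(C)(C)C)Oc2c(OC)cc([C@@H](O)[C@H](CO[Si](C)(C)C(C)(C)C)Oc3c(OC)cc([C@@H]4Oc5c(OC)cc(/C=C/C=O)cc5[C@H]4CO[Si](C)(C)C(C)(C)C)cc3OC)cc2OC)ccc1O[Si](C(C)C)(C(C)C)C(C)C | intermediate
35 | CNP0192639.1 | COc1cc([C@@H](O)[C@H](CO)Oc2c(OC)cc([C@@H](O)[C@H](CO)Oc3c(OC)cc([C@@H]4Oc5c(OC)cc(/C=C/C=O)cc5[C@H]4CO)cc3OC)cc2OC)ccc1O | target

## Step count and least certain steps

Total: 23 steps. Longest linear sequence: 16 steps (1–4, 6–10, 12, 18–23).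

**Step 21 (key step).** The most likely failure is that addition to the hindered, conjugated enol ethers is slow at the low temperature needed. The β‑aryloxy boranes can then expel the aryloxide with boron, which cleaves the C8–O ether, or the second alkene, flanked by two 2,6‑dimethoxyaryl groups, remains unreacted or reacts with weaker face selectivity. The aryloxy group is a better leaving group than the alkoxy groups of the known cases, which is why this risk is real.

The fallback builds the two units without boranes. It sets out from phenol 17 with aldehydes 9 and 24 and returns at 32.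
- Phenol 17 is alkylated with (R)-4-benzyl-3-(bromoacetyl)oxazolidin-2-one (K2CO3, acetone) to give the aryloxyacetyl imide F1.
- A dibutylboron syn aldol reaction with 9 gives the (2R,3S) adduct F2, which fixes C8' in the required S configuration.
- LiBH4 gives the threo diol F3, TBSCl silylates only the primary hydroxyl to give F4, and Cs2CO3 in wet DMF frees the ring B phenol to give F5.
- The cycle is repeated: alkylation gives imide F6; the boron aldol with 24 gives adduct F7 (one further equivalent of nBu2BOTf is taken up by the free C7' hydroxyl); LiBH4 gives triol F8; primary silylation gives F9, the 7S,8S,7'S,8'S isomer of 32.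
- Both benzylic carbinols are then corrected together: Dess–Martin oxidation gives diketone F10, and chelation‑controlled reduction with Zn(BH4)2 in ether at low temperature, through a chelate of the carbonyl and the C8 aryloxy oxygen, gives the anti, that is erythro, diol 32.

This detour is fully linear and takes eleven steps from 17, against five on the main line (steps 12 and 18–21) plus the five‑step side branch to aldehyde 27. Its reduction is the least selective stage, so it stays a reserve.

**Step 18.** The anion of phosphonate 20 carries an aryloxy group with two ortho methoxy groups and may add sluggishly to aldehyde 27 or give too much of the E enoate, which would lead to a threo unit. Step 15 tests the same reaction first on the small fragment.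

The fallback is an aldol–elimination route. It sets out from 17 and 27 and returns at 28. Alkylation of 17 with ethyl bromoacetate (K2CO3, acetone) gives the aryloxyacetate F11. Its lithium enolate (LiN(iPr)2, THF, −78 °C) adds to 27 to give the β‑hydroxy ester F12 as a diastereomer mixture. Mesylation (MsCl, Et3N) gives the mesylate F13, and E1cB elimination with DBU gives enoate 28, in which the Z isomer (aryl trans to the ester) is the thermodynamically favoured one. This detour also bypasses the carbenoid insertion of step 12.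

**Step 16.** Over‑reduction of the iminate to the benzylic amine, or incomplete reduction of one of the two functions, can occur when ester and nitrile are reduced in one flask with an excess of hydride.

The fallback reduces the two functions separately with different reagents. It sets out from 25 and returns at 27. LiBH4 (THF, 0 °C) reduces only the ester to the nitrile alcohol F14, TBSCl and imidazole give the silyl ether F15, and one equivalent of iBu2AlH in toluene at −78 °C followed by mild aqueous acid converts the nitrile into aldehyde 27.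

**Step 22.** At 90 °C with carbonate, palladium alkoxides of the free benzylic alcohols can undergo β‑hydride elimination, which oxidises an alcohol and reduces the bromide. The aryl TIPS ether can also be lost, and the regiochemistry of β‑hydride elimination can drift toward the saturated ester.

The fallback replaces the Heck reaction by a cross‑coupling that fixes the alkene position and runs under milder conditions. It sets out from 32 and returns at the acetal 33 and then 34, and makes no new compound (F0). It is a Suzuki–Miyaura coupling with (E)-2-(3,3-diethoxyprop-1-enyl)-4,4,5,5-tetramethyl-1,3,2-dioxaborolane (Pd(dppf)Cl2, K3PO4, dioxane/H2O, 70 °C), followed by the same dilute acid hydrolysis.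

## Further compounds

F1 | step 21 | (4R)-4-benzyl-3-(2-{4-[(2R,3S)-5-bromo-3-(TBSO-methyl)-7-methoxy-2,3-dihydro-1-benzofuran-2-yl]-2,6-dimethoxyphenoxy}acetyl)oxazolidin-2-one | COc1cc([C@@H]2Oc3c(OC)cc(Br)cc3[C@H]2CO[Si](C)(C)C(C)(C)C)cc(OC)c1OCC(=O)N1C(=O)OC[C@H]1Cc1ccccc1
F2 | step 21 | syn aldol adduct of F1 with 9, (2R,3S) in the propanoyl chain | COc1cc([C@H](O)[C@H](C(=O)N2C(=O)OC[C@H]2Cc2ccccc2)Oc2c(OC)cc([C@@H]3Oc4c(OC)cc(Br)cc4[C@H]3CO[Si](C)(C)C(C)(C)C)cc2OC)cc(OC)c1O[Si](C)(C)C(C)(C)C
F3 | step 21 | (7'S,8'S)-threo diol from F2 (ring B as TBS ether) | COc1cc([C@H](O)[C@H](CO)Oc2c(OC)cc([C@@H]3Oc4c(OC)cc(Br)cc4[C@H]3CO[Si](C)(C)C(C)(C)C)cc2OC)cc(OC)c1O[Si](C)(C)C(C)(C)C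
F4 | step 21 | C9' TBS ether of F3 | COc1cc([C@H](O)[C@H](CO[Si](C)(C)C(C)(C)C)Oc2c(OC)cc([C@@H]3Oc4c(OC)cc(Br)cc4[C@H]3CO[Si](C)(C)C(C)(C)C)cc2OC)cc(OC)c1O[Si](C)(C)C(C)(C)C
F5 | step 21 | ring B phenol from F4 | COc1cc([C@H](O)[C@H](CO[Si](C)(C)C(C)(C)C)Oc2c(OC)cc([C@@H]3Oc4c(OC)cc(Br)cc4[C@H]3CO[Si](C)(C)C(C)(C)C)cc2OC)cc(OC)c1O
F6 | step 21 | N-(aryloxyacetyl) (R)-4-benzyloxazolidin-2-one from F5 | COc1cc([C@H](O)[C@H](CO[Si](C)(C)C(C)(C)C)Oc2c(OC)cc([C@@H]3Oc4c(OC)cc(Br)cc4[C@H]3CO[Si](C)(C)C(C)(C)C)cc2OC)cc(OC)c1OCC(=O)N1C(=O)OC[C@H]1Cc1ccccc1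
F7 | step 21 | syn aldol adduct of F6 with 24, (2R,3S) in the new propanoyl chain | COc1cc([C@H](O)[C@H](C(=O)N2C(=O)OC[C@H]2Cc2ccccc2)Oc2c(OC)cc([C@H](O)[C@H](CO[Si](C)(C)C(C)(C)C)Oc3c(OC)cc([C@@H]4Oc5c(OC)cc(Br)cc5[C@H]4CO[Si](C)(C)C(C)(C)C)cc3OC)cc2OC)ccc1O[Si](C(C)C)(C(C)C)C(C)C
F8 | step 21 | (7S,8S,7'S,8'S)-triol from F7 (C9 hydroxyl free) | COc1cc([C@H](O)[C@H](CO)Oc2c(OC)cc([C@H](O)[C@H](CO[Si](C)(C)C(C)(C)C)Oc3c(OC)cc([C@@H]4Oc5c(OC)cc(Br)cc5[C@H]4CO[Si](C)(C)C(C)(C)C)cc3OC)cc2OC)ccc1O[Si](C(C)C)(C(C)C)C(C)C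
F9 | step 21 | (7S,8S,7'S,8'S) isomer of 32 (threo at both units) | COc1cc([C@H](O)[C@H](CO[Si](C)(C)C(C)(C)C)Oc2c(OC)cc([C@H](O)[C@H](CO[Si](C)(C)C(C)(C)C)Oc3c(OC)cc([C@@H]4Oc5c(OC)cc(Br)cc5[C@H]4CO[Si](C)(C)C(C)(C)C)cc3OC)cc2OC)ccc1O[Si](C(C)C)(C(C)C)C(C)C
F10 | step 21 | 7,7'-diketone from F9 (8S,8'S) | COc1cc(C(=O)[C@H](CO[Si](C)(C)C(C)(C)C)Oc2c(OC)cc(C(=O)[C@H](CO[Si](C)(C)C(C)(C)C)Oc3c(OC)cc([C@@H]4Oc5c(OC)cc(Br)cc5[C@H]4CO[Si](C)(C)C(C)(C)C)cc3OC)cc2OC)ccc1O[Si](C(C)C)(C(C)C)C(C)C
F11 | step 18 | ethyl 2-{4-[(2R,3S)-5-bromo-3-(TBSO-methyl)-7-methoxy-2,3-dihydro-1-benzofuran-2-yl]-2,6-dimethoxyphenoxy}acetate | CCOC(=O)COc1c(OC)cc([C@@H]2Oc3c(OC)cc(Br)cc3[C@H]2CO[Si](C)(C)C(C)(C)C)cc1OC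
F12 | step 18 | β-hydroxy ester from F11 and 27 (diastereomer mixture at C7' and C8') | COc1cc(/C=C(/CO[Si](C)(C)C(C)(C)C)Oc2c(OC)cc(C(O)C(C(=O)OCC)Oc3c(OC)cc([C@@H]4Oc5c(OC)cc(Br)cc5[C@H]4CO[Si](C)(C)C(C)(C)C)cc3OC)cc2OC)ccc1O[Si](C(C)C)(C(C)C)C(C)C
F13 | step 18 | methanesulfonate of F12 | COc1cc(/C=C(/CO[Si](C)(C)C(C)(C)C)Oc2c(OC)cc(C(OS(C)(=O)=O)C(C(=O)OCC)Oc3c(OC)cc([C@@H]4Oc5c(OC)cc(Br)cc5[C@H]4CO[Si](C)(C)C(C)(C)C)cc3OC)cc2OC)ccc1O[Si](C(C)C)(C(C)C)C(C)C
F14 | step 16 | 4-({(Z)-3-hydroxy-1-[3-methoxy-4-(triisopropylsilyloxy)phenyl]prop-1-en-2-yl}oxy)-3,5-dimethoxybenzonitrile | COc1cc(/C=C(/CO)Oc2c(OC)cc(C#N)cc2OC)ccc1O[Si](C(C)C)(C(C)C)C(C)C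
F15 | step 16 | 4-({(Z)-3-(tert-butyldimethylsilyloxy)-1-[3-methoxy-4-(triisopropylsilyloxy)phenyl]prop-1-en-2-yl}oxy)-3,5-dimethoxybenzonitrile | COc1cc(/C=C(/CO[Si](C)(C)C(C)(C)C)Oc2c(OC)cc(C#N)cc2OC)ccc1O[Si](C(C)C)(C(C)C)C(C)C
F0 | step 22 | none | none
A1 | alternative 1 | 4-[(2R,3S)-5-bromo-3-(hydroxymethyl)-7-methoxy-2,3-dihydro-1-benzofuran-2-yl]-2,6-dimethoxyphenol | COc1cc([C@@H]2Oc3c(OC)cc(Br)cc3[C@H]2CO)cc(OC)c1O
A2 | alternative 1 | (2S)-2-(5-bromo-2-hydroxy-3-methoxyphenyl)-1-(4-hydroxy-3,5-dimethoxyphenyl)propane-1,3-diol (either C1 epimer) | COc1cc(Br)cc([C@@H](CO)C(O)c2cc(OC)c(O)c(OC)c2)c1O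
A3 | alternative 1 | 4-[(2S)-2-(5-bromo-2-hydroxy-3-methoxyphenyl)-3-hydroxypropylidene]-2,6-dimethoxycyclohexa-2,5-dien-1-one | COC1=CC(=C[C@H](CO)c2cc(Br)cc(OC)c2O)C=C(OC)C1=O
A4 | alternative 2 | (2R,3S)-2-[4-(tert-butyldimethylsilyloxy)-3,5-dimethoxyphenyl]-7-methoxy-3-{[(2,2,6,6-tetramethylpiperidin-1-yl)oxy]methyl}-2,3-dihydro-1-benzofuran-5-carbaldehyde | COc1cc([C@@H]2Oc3c(OC)cc(C=O)cc3[C@H]2CON4C(C)(C)CCCC4(C)C)cc(OC)c1O[Si](C)(C)C(C)(C)C
A5 | alternative 2 | 4-({(1R)-1-[4-(tert-butyldimethylsilyloxy)-3,5-dimethoxyphenyl]prop-2-en-1-yl}oxy)-3-iodo-5-methoxybenzaldehyde | COc1cc(C=O)cc(I)c1O[C@H](C=C)c1cc(OC)c(O[Si](C)(C)C(C)(C)C)c(OC)c1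
A6 | alternative 3 | methyl (2R,3R)-5-bromo-2-[4-(tert-butyldimethylsilyloxy)-3,5-dimethoxyphenyl]-7-methoxy-2,3-dihydro-1-benzofuran-3-carboxylate (trans) | COc1cc([C@@H]2Oc3c(OC)cc(Br)cc3[C@H]2C(=O)OC)cc(OC)c1O[Si](C)(C)C(C)(C)C
A7 | alternative 3 | methyl 2-(5-bromo-3-methoxy-2-{[4-(tert-butyldimethylsilyloxy)-3,5-dimethoxyphenyl]methoxy}phenyl)-2-diazoacetate | COC(=O)C(=[N+]=[N-])c1cc(Br)cc(OC)c1OCc1cc(OC)c(O[Si](C)(C)C(C)(C)C)c(OC)c1
A8 | alternative 3 | methyl (2R,3S)-5-bromo-2-[4-(tert-butyldimethylsilyloxy)-3,5-dimethoxyphenyl]-7-methoxy-2,3-dihydro-1-benzofuran-3-carboxylate (cis) | COc1cc([C@@H]2Oc3c(OC)cc(Br)cc3[C@@H]2C(=O)OC)cc(OC)c1O[Si](C)(C)C(C)(C)C
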